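Everything rests on opening the pyran ring of the flavan unit (ring F) at C2–C3 and C4–C4a, which leaves an aryl oxocarbenium ion (O1=C2) and a two-carbon alkene. Before ring F exists, the flavan benzo ring (ring D) is a 2,4,6-trioxygenated phenyl group on flavone C3: its two free carbons, ortho to O1 (later C4a and C8), are equivalent and strongly nucleophilic, so the 6-linkage follows from symmetry. The key step is an enantioconvergent cationic [4+2] annulation (oxa-Povarov): a racemic O-aryl O-pivaloyl acetal is ionised by a chiral acid, benzyl N-vinylcarbamate adds, and ring D closes the ring. C2 (S) is set there; the C4 nitrogen is then removed reductively.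

Key step: step 8

Remark on labels: "flavone C…" refers to the chromen-4-one unit (benzo ring A, pyranone ring C, aryl ring B). O1, C2, C3, C4, C4a, C5–C8 and C8a without a prefix refer to the chroman unit (benzo ring D, pyran ring F, aryl ring E).
Assumption 1: the axis between flavone C3 and C6 carries no descriptor in the target, so rotamers or atropisomers about it are treated as one compound.
Assumption 2: the sense of induction of the chiral acid in step 8 cannot be predicted with certainty; the (R)-acid is written, and its equally available mirror image would be used if the wrong face of C2 is favoured.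

Step 1
Reactants: 1 apigenin
Product: 2 5,7-bis(benzyloxy)-2-[4-(benzyloxy)phenyl]-4H-chromen-4-one
Conditions: BnBr (4 equiv), K2CO3, DMF, 70 °C
Reagents that add atoms: benzyl bromide, BrCc1ccccc1
Why: Williamson etherification; excess benzyl bromide and heat should also alkylate the hydrogen-bonded 5-OH, so that no acidic proton is left for step 2.

Step 2
Reactants: 2 5,7-bis(benzyloxy)-2-[4-(benzyloxy)phenyl]-4H-chromen-4-one
Product: 3 5,7-bis(benzyloxy)-2-[4-(benzyloxy)phenyl]-3-iodo-4H-chromen-4-one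
Conditions: LiN(iPr)2 (LDA), THF, −78 °C; then I2, THF, −78 °C
Reagents that add atoms: iodine, II
Why: Deprotonation of the flavone at C3 (vinylic C–H next to the carbonyl group, lithium held by the C4 oxygen) followed by iodinolysis is a known lithiation–trapping of flavones; it fixes the halogen by acidity and so avoids electrophilic iodination of the electron-rich ring A.

Step 3
Reactants: 4 3,5-bis(benzyloxy)phenol
Product: 5 [3,5-bis(benzyloxy)phenoxy]triisopropylsilane
Conditions: TIPSCl, imidazole, DMF, rt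
Reagents that add atoms: chlorotriisopropylsilane, CC(C)[Si](Cl)(C(C)C)C(C)C
Why: Silyl ether formation; the bulky, non-coordinating silyl group marks the oxygen that becomes O1 and shields its two ortho carbons in step 4.

Step 4
Reactants: 5 [3,5-bis(benzyloxy)phenoxy]triisopropylsilane; 3 5,7-bis(benzyloxy)-2-[4-(benzyloxy)phenyl]-3-iodo-4H-chromen-4-one
Product: 8 5,7-bis(benzyloxy)-2-[4-(benzyloxy)phenyl]-3-[2,6-bis(benzyloxy)-4-(triisopropylsilyloxy)phenyl]-4H-chromen-4-one, via aryllithium 6 (not isolated), via arylzinc chloride 7 (not isolated)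
Conditions: 5, n-BuLi, THF, 0 °C; ZnCl2, THF, 0 °C to rt; then 3, Pd2(dba)3 (2.5 mol %), RuPhos (10 mol %), THF, 65 °C
Reagents that add atoms: none
Why: Directed ortho-metalation at the only C–H flanked by two coordinating benzyloxy groups, transmetalation to zinc and Negishi coupling with a bulky biarylphosphine on zerovalent palladium form a combination known to build biaryls with four ortho substituents; the arylzinc does not add to the chromone carbonyl group.

Step 5
Reactants: 8 5,7-bis(benzyloxy)-2-[4-(benzyloxy)phenyl]-3-[2,6-bis(benzyloxy)-4-(triisopropylsilyloxy)phenyl]-4H-chromen-4-one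
Product: 9 5,7-bis(benzyloxy)-2-[4-(benzyloxy)phenyl]-3-[2,6-bis(benzyloxy)-4-hydroxyphenyl]-4H-chromen-4-one
Conditions: TBAF, AcOH, THF, 0 °C
Reagents that add atoms: none
Why: Fluoride-induced desilylation; acetic acid buffers the phenoxide, and only the future O1 is set free.

Step 6
Reactants: 10 4-hydroxybenzaldehyde
Product: 11 benzyl 4-formylphenyl carbonate
Conditions: CbzCl, Et3N, CH2Cl2, 0 °C
Reagents that add atoms: benzyl chloroformate, O=C(Cl)OCc1ccccc1
Why: O-Acylation of the phenol with a chloroformate gives an electron-poor, hydrogenolysable carbonate, which later raises the electrophilicity of the oxocarbenium ion and protects the C2–O1 bond from acid.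

Step 7
Reactants: 11 benzyl 4-formylphenyl carbonate; 9 5,7-bis(benzyloxy)-2-[4-(benzyloxy)phenyl]-3-[2,6-bis(benzyloxy)-4-hydroxyphenyl]-4H-chromen-4-one
Product: 13 rac-{4-[(benzyloxycarbonyl)oxy]phenyl}{3,5-bis(benzyloxy)-4-[5,7-bis(benzyloxy)-2-(4-benzyloxyphenyl)-4-oxo-4H-chromen-3-yl]phenoxy}methyl pivalate, via chloro ester 12 (not isolated)
Conditions: 11, PivCl (0.95 equiv), ZnCl2 (2 mol %), CH2Cl2, 0 °C to rt, concentrate; then 9, Cs2CO3, DMF, 0 °C; chromatography on Et3N-deactivated silica
Reagents that add atoms: pivaloyl chloride, CC(C)(C)C(=O)Cl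
Why: ZnCl2-catalysed addition of an acyl chloride to an aldehyde gives the 1-chloroalkyl ester, and O-alkylation of a phenoxide with such an ester is the known route to acyloxyalkyl aryl ethers; the tert-butyl group blocks attack at the ester carbonyl group, and the new acetal centre is racemic on purpose.

Step 8
Reactants: 13 rac-{4-[(benzyloxycarbonyl)oxy]phenyl}{3,5-bis(benzyloxy)-4-[5,7-bis(benzyloxy)-2-(4-benzyloxyphenyl)-4-oxo-4H-chromen-3-yl]phenoxy}methyl pivalate; 14 benzyl N-vinylcarbamate
Product: 17 benzyl N-[(2S,4S)-5,7-bis(benzyloxy)-2-{4-[(benzyloxycarbonyl)oxy]phenyl}-6-{5,7-bis(benzyloxy)-2-[4-(benzyloxy)phenyl]-4-oxo-4H-chromen-3-yl}chroman-4-yl]carbamate, via oxocarbenium ion 15 (not isolated), via N-acyliminium ion 16 (not isolated)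
Conditions: (R)-3,3'-bis(2,4,6-triisopropylphenyl)-1,1'-binaphthyl-2,2'-diyl N-triflylphosphoramide (10 mol %), 14 (1.5 equiv, slow addition), 4 Å MS, toluene/CH2Cl2, −40 °C
Reagents that add atoms: none
Why: Proposed new method: the chiral acid protonates the pivalate of racemic 13 and expels pivalic acid, so both enantiomers converge on the planar (E)-aryl oxocarbenium ion 15, held in a contact ion pair with the chiral phosphoramidate; the CH2 terminus of 14, hydrogen-bonded through its N–H to the same anion, adds to C2 (bond C2–C3) to give N-acyliminium ion 16, which is captured by the neighbouring carbon of ring D (bond C4–C4a) with loss of the proton that regenerates the acid. The closest known reaction types are the SnCl4-promoted racemic oxa-Povarov annulation of aryl acetals with alkenes, the chiral phosphoric acid-catalysed Povarov reaction of N-aryl imines with this same enecarbamate, and chiral-anion-controlled additions to oxocarbenium ions; only their combination is new. Ring F is closed as a formal inverse-demand [4π+2π] cycloaddition of the cationic 2-oxadiene C2=O1–C8a=C4a, which in its stepwise reading is a 6-exo-trig Friedel–Crafts closure on the C4=N bond. C2 is controlled by the chiral anion, which should leave the Si face of C2 open (2S), while C4 follows from a chair-like closure with both substituents equatorial (2,4-cis, 4S) and is erased in step 9. Chemoselective ionisation is secured by the leaving group (the acyloxycarbenium ion that loss of the aryloxide would give is far less stabilised than 15), regioselectivity by the local symmetry of ring D (both carbons ortho to O1 are equivalent and the para carbon carries the flavone), and the orientation of the alkene by its nitrogen, which places CH2 at C3. The electron-poor carbonate on ring E should keep the C2–O1 bond of 17 from re-ionising, so the new centre should not racemise under the acid.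

Step 9
Reactants: 17 benzyl N-[(2S,4S)-5,7-bis(benzyloxy)-2-{4-[(benzyloxycarbonyl)oxy]phenyl}-6-{5,7-bis(benzyloxy)-2-[4-(benzyloxy)phenyl]-4-oxo-4H-chromen-3-yl}chroman-4-yl]carbamate
Product: 18 benzyl 4-[(2S)-5,7-bis(benzyloxy)-6-{5,7-bis(benzyloxy)-2-[4-(benzyloxy)phenyl]-4-oxo-4H-chromen-3-yl}chroman-2-yl]phenyl carbonate
Conditions: Et3SiH (5 equiv), TFA (10 vol %), CH2Cl2, −20 to 0 °C
Reagents that add atoms: none
Why: Ionic hydrogenation; the C4–N bond is that of a secondary 2,4,6-trialkoxybenzyl carbamate, the bond type that TFA and a silane cleave in trimethoxybenzyl-protected amides, so it ionises and takes up hydride, whereas the C2–O1 bond next to the electron-poor ring E stays closed and C2 keeps its configuration.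

Step 10
Reactants: 18 benzyl 4-[(2S)-5,7-bis(benzyloxy)-6-{5,7-bis(benzyloxy)-2-[4-(benzyloxy)phenyl]-4-oxo-4H-chromen-3-yl}chroman-2-yl]phenyl carbonate
Product: 19 5,7-dihydroxy-3-[(2S)-5,7-dihydroxy-2-(4-hydroxyphenyl)chroman-6-yl]-2-(4-hydroxyphenyl)-4H-chromen-4-one (target)
Conditions: H2 (1 atm), Pd(OH)2/C, THF/MeOH, rt
Reagents that add atoms: none
Why: Catalytic hydrogenolysis removes the five benzyl ethers and the benzyl carbonate (which loses CO2) under neutral conditions, under which the tetrasubstituted flavone C2=C3 bond and the cyclic C2–O1 ether are known to persist, so the (2S) centre is not touched.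

Compound list
1 | apigenin | O=c1cc(-c2ccc(O)cc2)oc2cc(O)cc(O)c12 | starting material
2 | 5,7-bis(benzyloxy)-2-[4-(benzyloxy)phenyl]-4H-chromen-4-one | O=c1cc(-c2ccc(OCc3ccccc3)cc2)oc2cc(OCc3ccccc3)cc(OCc3ccccc3)c12 | intermediate
3 | 3-iodo derivative of 2 | O=c1c(I)c(-c2ccc(OCc3ccccc3)cc2)oc2cc(OCc3ccccc3)cc(OCc3ccccc3)c12 | intermediate
4 | 3,5-bis(benzyloxy)phenol | Oc1cc(OCc2ccccc2)cc(OCc2ccccc2)c1 | starting material
5 | [3,5-bis(benzyloxy)phenoxy]triisopropylsilane | CC(C)[Si](Oc1cc(OCc2ccccc2)cc(OCc2ccccc2)c1)(C(C)C)C(C)C | intermediate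
6 | 2,6-bis(benzyloxy)-4-(triisopropylsilyloxy)phenyllithium | [Li]c1c(OCc2ccccc2)cc(O[Si](C(C)C)(C(C)C)C(C)C)cc1OCc1ccccc1 | intermediate
7 | 2,6-bis(benzyloxy)-4-(triisopropylsilyloxy)phenylzinc chloride | Cl[Zn]c1c(OCc2ccccc2)cc(O[Si](C(C)C)(C(C)C)C(C)C)cc1OCc1ccccc1 | intermediate
8 | 3-[2,6-bis(benzyloxy)-4-(triisopropylsilyloxy)phenyl] derivative of 2 | O=c1c(-c2c(OCc3ccccc3)cc(O[Si](C(C)C)(C(C)C)C(C)C)cc2OCc2ccccc2)c(-c2ccc(OCc3ccccc3)cc2)oc2cc(OCc3ccccc3)cc(OCc3ccccc3)c12 | intermediate
9 | 3-[2,6-bis(benzyloxy)-4-hydroxyphenyl] derivative of 2 | O=c1c(-c2c(OCc3ccccc3)cc(O)cc2OCc2ccccc2)c(-c2ccc(OCc3ccccc3)cc2)oc2cc(OCc3ccccc3)cc(OCc3ccccc3)c12 | intermediate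
10 | 4-hydroxybenzaldehyde | O=Cc1ccc(O)cc1 | starting material
11 | benzyl 4-formylphenyl carbonate | O=Cc1ccc(OC(=O)OCc2ccccc2)cc1 | intermediate
12 | rac-chloro{4-[(benzyloxycarbonyl)oxy]phenyl}methyl pivalate | CC(C)(C)C(=O)OC(Cl)c1ccc(OC(=O)OCc2ccccc2)cc1 | intermediate
13 | racemic O-aryl O-pivaloyl acetal of 11 on the free oxygen of 9 | O=c1c(-c2c(OCc3ccccc3)cc(OC(OC(=O)C(C)(C)C)c3ccc(OC(=O)OCc4ccccc4)cc3)cc2OCc2ccccc2)c(-c2ccc(OCc3ccccc3)cc2)oc2cc(OCc3ccccc3)cc(OCc3ccccc3)c12 | intermediate
14 | benzyl N-vinylcarbamate | C=CNC(=O)OCc1ccccc1 | starting material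
15 | (E)-aryl oxocarbenium ion (cation drawn; counter-ion is the chiral phosphoramidate) | O=c1c(-c2c(OCc3ccccc3)cc(/[O+]=C/c3ccc(OC(=O)OCc4ccccc4)cc3)cc2OCc2ccccc2)c(-c2ccc(OCc3ccccc3)cc2)oc2cc(OCc3ccccc3)cc(OCc3ccccc3)c12 | intermediate
16 | (S)-3-aryl-3-aryloxypropylidene N-acyliminium ion (cation drawn; same counter-ion) | O=c1c(-c2c(OCc3ccccc3)cc(O[C@@H](CC=[NH+]C(=O)OCc3ccccc3)c3ccc(OC(=O)OCc4ccccc4)cc3)cc2OCc2ccccc2)c(-c2ccc(OCc3ccccc3)cc2)oc2cc(OCc3ccccc3)cc(OCc3ccccc3)c12 | intermediate
17 | (2S,4S)-4-(benzyloxycarbonylamino)flavan cycloadduct | O=c1c(-c2c(OCc3ccccc3)cc3c(c2OCc2ccccc2)[C@@H](NC(=O)OCc2ccccc2)C[C@@H](c2ccc(OC(=O)OCc4ccccc4)cc2)O3)c(-c2ccc(OCc3ccccc3)cc2)oc2cc(OCc3ccccc3)cc(OCc3ccccc3)c12 | intermediate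
18 | protected (2S)-flavan (five benzyl ethers, one benzyl carbonate) | O=c1c(-c2c(OCc3ccccc3)cc3c(c2OCc2ccccc2)CC[C@@H](c2ccc(OC(=O)OCc4ccccc4)cc2)O3)c(-c2ccc(OCc3ccccc3)cc2)oc2cc(OCc3ccccc3)cc(OCc3ccccc3)c12 | intermediate
19 | 5,7-dihydroxy-3-[(2S)-5,7-dihydroxy-2-(4-hydroxyphenyl)chroman-6-yl]-2-(4-hydroxyphenyl)-4H-chromen-4-one | O=c1c(-c2c(O)cc3c(c2O)CC[C@@H](c2ccc(O)cc2)O3)c(-c2ccc(O)cc2)oc2cc(O)cc(O)c12 | target

Total step count: 10. Longest linear sequence: 8 (steps 1, 2, 4, 5, 7, 8, 9, 10).

Steps most likely to fail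

1. Step 8.
- What may go wrong: poor facial selectivity in a loosely bound ion pair of a very large cation, acid-induced self-condensation of the enecarbamate, or intermolecular Friedel–Crafts capture of the cation by ring D of a second molecule.
- The fallback uses known chemistry only, sets out from 9 and comes back at 19.
- Casnati–Skattebøl ortho-formylation of 9 (MgCl2, Et3N, paraformaldehyde, MeCN, reflux) should give the salicylaldehyde F1. The same symmetry argument makes either ortho carbon equivalent.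
- Claisen–Schmidt condensation with commercial 4'-benzyloxyacetophenone (Ba(OH)2, MeOH/THF, rt) should give the (E)-enone F2.
- Hydrogenation of the C=C bond (H2, RhCl(PPh3)3, toluene/EtOH) should give the saturated ketone F3.
- Noyori transfer hydrogenation (RuCl[(R,R)-TsDPEN](p-cymene), HCO2H/Et3N) should give the (R)-carbinol F4.
- Mitsunobu cyclisation (PPh3, DIAD, THF, 0 °C), in which the phenol displaces the activated carbinol with inversion, should give the hexa-O-benzyl (2S)-flavan F5.
- Hydrogenolysis of F5 under the conditions of step 10 gives 19.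

2. Step 4.
- What may go wrong: diversion of the lithiation to benzylic deprotonation with Wittig rearrangement, and loss of the organometal to protodemetalation while the coupling at the fourfold ortho-substituted axis lags.
- The fallback replaces C–H metalation and zinc by electrophilic halogenation and boron. It sets out from 5 (and 3) and comes back at 8.
- Bromination of 5 (NBS, MeCN, 0 °C) should go to the carbon between the two benzyloxy groups, para to the bulky silyloxy group, and give the aryl bromide F6.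
- Bromine–lithium exchange (n-BuLi, THF, −78 °C) is much faster than deprotonation. Trapping with 2-isopropoxy-4,4,5,5-tetramethyl-1,3,2-dioxaborolane should give the pinacol boronate F7.
- Suzuki–Miyaura coupling of F7 with 3 (Pd(OAc)2, SPhos, K3PO4, toluene/H2O, 80 °C) gives 8.

3. Step 7.
- What may go wrong: reversion of the chloro ester to aldehyde and acyl chloride, transfer of a pivaloyl or benzyloxycarbonyl group to the phenoxide, and hydrolysis of the acetal during purification.
- The fallback makes the O–C bond with a robust α-bromoketone and creates the acyloxy leaving group afterwards by oxygen insertion. It sets out from 9 and comes back at 17.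
- Commercial 4-hydroxyphenylacetone with CbzCl/Et3N should give the aryl carbonate F8.
- Bromination at the benzylic α-carbon (NBS, cat. TsOH, MeCN) should give the bromoketone F9.
- O-Alkylation of 9 with F9 (Cs2CO3, acetone, rt) should give the α-aryloxy ketone F10.
- Baeyer–Villiger oxidation (mCPBA, NaHCO3, CH2Cl2, 0 °C), with migration of the α-aryloxybenzyl carbon rather than methyl, should give the α-acetoxy ether F11.
- F11 is taken into step 8 in place of 13 and gives 17.

Further compounds
F1 | step 8 | 3-[2,6-bis(benzyloxy)-3-formyl-4-hydroxyphenyl]-5,7-bis(benzyloxy)-2-[4-(benzyloxy)phenyl]-4H-chromen-4-one | O=c1c(-c2c(OCc3ccccc3)cc(O)c(C=O)c2OCc2ccccc2)c(-c2ccc(OCc3ccccc3)cc2)oc2cc(OCc3ccccc3)cc(OCc3ccccc3)c12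
F2 | step 8 | (E)-enone from F1 and 4'-benzyloxyacetophenone | O=c1c(-c2c(OCc3ccccc3)cc(O)c(/C=C/C(=O)c3ccc(OCc4ccccc4)cc3)c2OCc2ccccc2)c(-c2ccc(OCc3ccccc3)cc2)oc2cc(OCc3ccccc3)cc(OCc3ccccc3)c12
F3 | step 8 | saturated ketone from F2 | O=c1c(-c2c(OCc3ccccc3)cc(O)c(CCC(=O)c3ccc(OCc4ccccc4)cc3)c2OCc2ccccc2)c(-c2ccc(OCc3ccccc3)cc2)oc2cc(OCc3ccccc3)cc(OCc3ccccc3)c12
F4 | step 8 | (R)-carbinol from F3 | O=c1c(-c2c(OCc3ccccc3)cc(O)c(CC[C@@H](O)c3ccc(OCc4ccccc4)cc3)c2OCc2ccccc2)c(-c2ccc(OCc3ccccc3)cc2)oc2cc(OCc3ccccc3)cc(OCc3ccccc3)c12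
F5 | step 8 | hexa-O-benzyl ether of 19, (2S) | O=c1c(-c2c(OCc3ccccc3)cc3c(c2OCc2ccccc2)CC[C@@H](c2ccc(OCc4ccccc4)cc2)O3)c(-c2ccc(OCc3ccccc3)cc2)oc2cc(OCc3ccccc3)cc(OCc3ccccc3)c12
F6 | step 4 | [3,5-bis(benzyloxy)-4-bromophenoxy]triisopropylsilane | CC(C)[Si](Oc1cc(OCc2ccccc2)c(Br)c(OCc2ccccc2)c1)(C(C)C)C(C)C
F7 | step 4 | pinacol 2,6-bis(benzyloxy)-4-(triisopropylsilyloxy)phenylboronate | CC(C)[Si](Oc1cc(OCc2ccccc2)c(B2OC(C)(C)C(C)(C)O2)c(OCc2ccccc2)c1)(C(C)C)C(C)C
F8 | step 7 | benzyl 4-(2-oxopropyl)phenyl carbonate | CC(=O)Cc1ccc(OC(=O)OCc2ccccc2)cc1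
F9 | step 7 | rac-benzyl 4-(1-bromo-2-oxopropyl)phenyl carbonate | CC(=O)C(Br)c1ccc(OC(=O)OCc2ccccc2)cc1
F10 | step 7 | racemic α-aryloxy ketone from 9 and F9 | O=c1c(-c2c(OCc3ccccc3)cc(OC(C(C)=O)c3ccc(OC(=O)OCc4ccccc4)cc3)cc2OCc2ccccc2)c(-c2ccc(OCc3ccccc3)cc2)oc2cc(OCc3ccccc3)cc(OCc3ccccc3)c12
F11 | step 7 | racemic α-acetoxy ether (acetate analogue of 13) | O=c1c(-c2c(OCc3ccccc3)cc(OC(OC(C)=O)c3ccc(OC(=O)OCc4ccccc4)cc3)cc2OCc2ccccc2)c(-c2ccc(OCc3ccccc3)cc2)oc2cc(OCc3ccccc3)cc(OCc3ccccc3)c12
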